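Labels: rings A (prenylated) and B and the oxepine use dibenzo[b,f]oxepine numbers (O5, C10, C11). Ca is the cyclobutane CH on C11, Cb and Cc are the ring-fusion CH groups, and Cd is the quaternary C(CH3)–O carbon.
Cuts, in retrosynthetic order: C2–prenyl, O–Cd (pyran), O5–C5a (oxepine), C11–C11a (ring A), C10–C9a (ring B), C11=Ca, and last the cyclobutane bonds Ca–CMe2 and Cb–Cc.
Enabling feature: Cd is the tertiary end of the C3=C4 alkene of a methylcyclopentene fused to the cyclobutane. The C10 ketone oxygen hangs from Ca on the concave face, so O, C10, C11, Ca, Cb and Cd already outline the six-membered pyran.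
Forward order: cyclobutane and cyclopentene form together (ketene [2+2]); then come the C11–C10–ring B chain, ring A on C11, the oxepine, the pyran, and the prenyl group last.
Stereochemistry: Cb and Cc come from an enzymatic kinetic resolution of the cis-fused ketone, Ca from hydride delivery to the convex face, and Cd from the concave-face tether. C11 ends up trigonal.

Key step: step 12

Assumption: geranic acid is used as its commercial 2E/2Z mixture because both isomers give the same vinylketene, and every compound stereogenic at C11 is carried as an epimer mixture because C11 becomes sp2 in step 12.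

Step 1
Reactants: 1 geranic acid (3,7-dimethylocta-2,6-dienoic acid; 2E/2Z mixture)
Product: 4 (±)-cis-4,7,7-trimethylbicyclo[3.2.0]hept-3-en-6-one (racemic filifolone), via mixed anhydride 2 (not isolated), via vinylketene 3 (not isolated)
Conditions: Ac2O, NaOAc, reflux (about 140 °C)
Reagents that add atoms: none
Why: Acetate-promoted loss of acetic acid from the mixed anhydride with removal of a C4 proton gives the vinylketene, and its intramolecular ketene–alkene [2+2] cycloaddition onto the Me2C=CH unit is a known route to this ketone that forms Ca–CMe2 and Cb–Cc at once and can only give the cis ring fusion (as the racemate).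

Step 2
Reactants: 4 (±)-cis-4,7,7-trimethylbicyclo[3.2.0]hept-3-en-6-one
Product: 5 (1S,5S)-4,7,7-trimethylbicyclo[3.2.0]hept-3-en-6-one
Conditions: ketoreductase (panel hit selective for the (1R,5R)-ketone), NADP+ (cat), iPrOH, phosphate buffer pH 7, 30 °C, run to just past half conversion; chromatography
Reagents that add atoms: none
Why: Enzymatic kinetic resolution by enantioselective ketone reduction is well established for bicyclo[3.2.0]heptenones, so an enzyme chosen to reduce only the (1R,5R)-ketone to its easily separated endo alcohol should leave the (1S,5S)-ketone, which fixes Cb and Cc in the sense of the target.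

Step 3
Reactants: 5 (1S,5S)-4,7,7-trimethylbicyclo[3.2.0]hept-3-en-6-one; 6 diethyl {2-[methoxy(methyl)amino]-2-oxoethyl}phosphonate
Product: 7 N-methoxy-N-methyl-2-[(1S,5S)-4,7,7-trimethylbicyclo[3.2.0]hept-3-en-6-ylidene]acetamide (E/Z mixture)
Conditions: 6 (1.5 equiv), NaH (1.3 equiv), THF, 0 °C to reflux
Reagents that add atoms: none
Why: The Horner–Wadsworth–Emmons reaction works on cyclobutanones because carbanion addition relieves angle strain, the phosphonate kept in excess over NaH buffers the medium so that the doubly allylic Cb–H is not removed, and the alkene geometry does not matter for what follows.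

Step 4
Reactants: 8 4-bromo-3-fluorophenol
Product: 9 1-bromo-2-fluoro-4-(methoxymethoxy)benzene
Conditions: MOMCl, iPr2NEt, CH2Cl2, 0 °C to rt
Reagents that add atoms: chloromethyl methyl ether, COCCl
Why: Routine O-alkylation of a phenol gives an acetal that withstands the organomagnesium, CuH, palladium/base, fluoride and cobalt/silane conditions ahead.

Step 5
Reactants: 9 1-bromo-2-fluoro-4-(methoxymethoxy)benzene; 7 N-methoxy-N-methyl-2-[(1S,5S)-4,7,7-trimethylbicyclo[3.2.0]hept-3-en-6-ylidene]acetamide
Product: 11 1-[2-fluoro-4-(methoxymethoxy)phenyl]-2-[(1S,5S)-4,7,7-trimethylbicyclo[3.2.0]hept-3-en-6-ylidene]ethan-1-one (E/Z mixture), via arylmagnesium chloride 10 (not isolated)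
Conditions: 9, iPrMgCl·LiCl, THF, −10 °C; then 7, −20 to 0 °C; aq NH4Cl
Reagents that add atoms: none
Why: Bromine–magnesium exchange is accelerated by the ortho fluorine and gives an arylmagnesium that is stable below 0 °C, and in the Weinreb ketone synthesis the chelated tetrahedral adduct holds until work-up, so that a single 1,2-addition forms the C10–C9a bond without attack at the hindered β-carbon.

Step 6
Reactants: 11 1-[2-fluoro-4-(methoxymethoxy)phenyl]-2-[(1S,5S)-4,7,7-trimethylbicyclo[3.2.0]hept-3-en-6-ylidene]ethan-1-one
Product: 13 1-[2-fluoro-4-(methoxymethoxy)phenyl]-2-[(1S,5R,6R)-4,7,7-trimethylbicyclo[3.2.0]hept-3-en-6-yl]ethan-1-one (side chain endo), via phenylsilyl enol ether 12 (not isolated)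
Conditions: [(Ph3P)CuH]6 (cat), PhSiH3, toluene, rt; then aq NH4Cl
Reagents that add atoms: none
Why: CuH-catalysed conjugate reduction of β,β-disubstituted aryl enones is standard and ignores the isolated alkene, the C–F bond and the acetal, and since the concave face of Ca is screened by the cyclopentene ring the hydride arrives on the convex face, which sets Ca with the side chain endo (cis to Cd).

Step 7
Reactants: 14 4-bromoresorcinol (4-bromobenzene-1,3-diol)
Product: 15 2-bromo-5-[(tert-butyldimethylsilyl)oxy]phenol
Conditions: TBSCl (1.0 equiv), imidazole, CH2Cl2–DMF, −10 to 0 °C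
Reagents that add atoms: tert-butyldimethylsilyl chloride, CC(C)(C)[Si](C)(C)Cl
Why: Silylation under steric control should pick the hydroxyl para to bromine over the one flanked by bromine, as in known monoprotections of this diol, and any regioisomer is removed by chromatography.

Step 8
Reactants: 15 2-bromo-5-[(tert-butyldimethylsilyl)oxy]phenol
Product: 16 2-bromo-5-[(tert-butyldimethylsilyl)oxy]-4-iodophenol
Conditions: NIS, MeCN, 0 °C, dark
Reagents that add atoms: N-iodosuccinimide, O=C1CCC(=O)N1I
Why: Electrophilic aromatic iodination of the free phenol goes para to the hydroxyl, because one ortho site carries bromine and the other is wedged between the two oxygens.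

Step 9
Reactants: 16 2-bromo-5-[(tert-butyldimethylsilyl)oxy]-4-iodophenol
Product: 17 [4-bromo-2-iodo-5-(methoxymethoxy)phenoxy](tert-butyl)dimethylsilane
Conditions: MOMCl, iPr2NEt, CH2Cl2, 0 °C to rt
Reagents that add atoms: chloromethyl methyl ether, COCCl
Why: Routine O-alkylation caps the remaining phenol with the same acetal as on ring B, so that one operation frees both phenols at the end while the silyl ether stays orthogonal.

Step 10
Reactants: 13 1-[2-fluoro-4-(methoxymethoxy)phenyl]-2-[(1S,5R,6R)-4,7,7-trimethylbicyclo[3.2.0]hept-3-en-6-yl]ethan-1-one; 17 [4-bromo-2-iodo-5-(methoxymethoxy)phenoxy](tert-butyl)dimethylsilane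
Product: 18 2-{5-bromo-2-[(tert-butyldimethylsilyl)oxy]-4-(methoxymethoxy)phenyl}-1-[2-fluoro-4-(methoxymethoxy)phenyl]-2-[(1S,5R,6S)-4,7,7-trimethylbicyclo[3.2.0]hept-3-en-6-yl]ethan-1-one (both C11 epimers)
Conditions: Pd2(dba)3 (cat), Xantphos, K3PO4, toluene, 80 °C
Reagents that add atoms: none
Why: Palladium-catalysed α-arylation of aryl alkyl ketones with Xantphos and a weak phosphate base is well precedented, the only enolisable site is C11, oxidative addition favours the aryl iodide over the electron-rich bromide flanked by its acetal, crowding stops a second arylation, and the configuration of the new C11 centre is irrelevant.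

Step 11
Reactants: 18 the α-aryl ketone of step 10
Product: 20 2-bromo-3,7-bis(methoxymethoxy)-11-[(1S,5R,6S)-4,7,7-trimethylbicyclo[3.2.0]hept-3-en-6-yl]dibenzo[b,f]oxepin-10(11H)-one (both C11 epimers), via caesium phenoxide 19 (not isolated)
Conditions: CsF, DMF, 90 °C
Reagents that add atoms: none
Why: Fluoride cleaves the aryl silyl ether and the phenoxide displaces the fluoride ortho to the ketone in an intramolecular SNAr reaction, a standard way to close the seven-membered ring of dibenzoxepinones, with the released fluoride carrying the desilylation on.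

Step 12
Reactants: 20 2-bromo-3,7-bis(methoxymethoxy)-11-[(1S,5R,6S)-4,7,7-trimethylbicyclo[3.2.0]hept-3-en-6-yl]dibenzo[b,f]oxepin-10(11H)-one
Product: 21 hexacyclic bromo enol ether (bis(MOM) ether of the target with Br at C2 in place of prenyl; C10=C11 enol ether, O–Cd bond closed; Ca R, Cb R, Cc S, Cd R)
Conditions: Co(L) (5 mol %; H2L = N,N'-bis(3,5-di-tert-butylsalicylidene)-2,3-dimethylbutane-2,3-diamine; divalent cobalt), N-fluoro-2,4,6-trimethylpyridinium triflate (2 equiv), PhSiH3 (2 equiv), PhCF3, 0 °C to rt, argon
Reagents that add atoms: none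
Why: Proposed new method: the hydride (L)Co–H formed from Co(L), the N-fluoropyridinium salt and PhSiH3 passes a hydrogen atom to the CH end (C3) of the cyclopentene, the tertiary Cd radical is caught by divalent cobalt faster than the cyclobutylcarbinyl radical can open (either β-scission would give only a secondary radical), one-electron oxidation of the (L)Co–alkyl makes Cd electrophilic, the C10 carbonyl oxygen (made electron-rich by the para acetal oxygen of ring B) bonds to Cd, and the liberated collidine removes the acidic C11–H from the oxocarbenium ion to give the C10=C11 enol ether. The closest known reaction type is cobalt-salen MHAT radical-polar crossover hydroalkoxylation, including its variants in which an ester or carbamate carbonyl oxygen is the nucleophile, whereas capture by a ketone oxygen with loss of the α-proton has not been shown. The pyran (O, C10, C11, Ca, Cb, Cd) closes in a 6-exo mode with respect to the C3=C4 alkene. Cd is the only new stereocentre and is set by the substrate, because the ketone hangs from Ca on the concave face and its oxygen can reach Cd only cis to the cyclobutane, which leaves the methyl group on the convex face. The step needs Markovnikov regioselectivity, chemoselectivity and a cation that does not rearrange, and these are secured because the alkene is trisubstituted with a single tertiary terminus, the prenyl alkene is held back as an inert aryl bromide, attack by C11 would need a four-membered ring, C1 of ring A is meta to both oxygens, and ring expansion of the cyclobutane would lead to a 7-norbornyl-type cation. Both C11 epimers converge because C11 becomes trigonal.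

Step 13
Reactants: 21 hexacyclic bromo enol ether; 22 prenylboronic acid pinacol ester (4,4,5,5-tetramethyl-2-(3-methylbut-2-en-1-yl)-1,3,2-dioxaborolane)
Product: 23 bis(MOM) ether of the target (3,7-bis(methoxymethoxy)-2-prenyl hexacycle)
Conditions: PdCl2(IPent)(3-chloropyridine) (cat; IPent = 1,3-bis[2,6-di(pentan-3-yl)phenyl]imidazol-2-ylidene), 5 M aq KOH, THF, 65 °C
Reagents that add atoms: none
Why: Suzuki–Miyaura coupling of 3,3-disubstituted allylboronates with this bulky carbene–palladium precatalyst and aqueous KOH is known to bond the aryl group to the α-carbon and so should give the linear prenyl group, while acetals and the enol ether are stable to base.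

Step 14
Reactants: 23 bis(MOM) ether of the target
Product: 25 CNP0185814.1 (target), via bis(trimethylsilyl) ether 24 (not isolated)
Conditions: TMSOTf (4 equiv), 2,2'-bipyridyl (6 equiv), MeCN, 0 °C to rt; then H2O, rt
Reagents that add atoms: none
Why: The TMSOTf/2,2'-bipyridyl pair converts aryl MOM ethers into aryl trimethylsilyl ethers in a buffered, non-protic medium and water then hydrolyses these, a known mild deprotection that should spare the enol ether, the tertiary O–Cd bond and the ortho-prenylphenol, and it touches no stereocentre.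

Compound list
1 | geranic acid (2E/2Z mixture) | CC(C)=CCCC(C)=CC(O)=O | starting material
2 | acetic geranic anhydride | CC(C)=CCCC(C)=CC(=O)OC(C)=O | intermediate
3 | (3Z)-3,7-dimethylocta-1,3,6-trien-1-one (vinylketene) | O=C=C/C(C)=C\CC=C(C)C | intermediate
4 | (±)-cis-4,7,7-trimethylbicyclo[3.2.0]hept-3-en-6-one (racemate) | CC1=CCC2C1C(=O)C2(C)C | intermediate
5 | (1S,5S)-4,7,7-trimethylbicyclo[3.2.0]hept-3-en-6-one | O=C1[C@H]2[C@H](CC=C2C)C1(C)C | intermediate
6 | diethyl {2-[methoxy(methyl)amino]-2-oxoethyl}phosphonate | CCOP(=O)(CC(=O)N(C)OC)OCC | starting material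
7 | N-methoxy-N-methyl-2-[(1S,5S)-4,7,7-trimethylbicyclo[3.2.0]hept-3-en-6-ylidene]acetamide (E/Z mixture) | CON(C)C(=O)C=C1[C@H]2[C@H](CC=C2C)C1(C)C | intermediate
8 | 4-bromo-3-fluorophenol | Oc1ccc(Br)c(F)c1 | starting material
9 | 1-bromo-2-fluoro-4-(methoxymethoxy)benzene | COCOc1ccc(Br)c(F)c1 | intermediate
10 | [2-fluoro-4-(methoxymethoxy)phenyl]magnesium chloride (LiCl complex) | COCOc1ccc([Mg]Cl)c(F)c1 | intermediate
11 | 1-[2-fluoro-4-(methoxymethoxy)phenyl]-2-[(1S,5S)-4,7,7-trimethylbicyclo[3.2.0]hept-3-en-6-ylidene]ethan-1-one (E/Z mixture) | COCOc1ccc(C(=O)C=C2[C@H]3[C@H](CC=C3C)C2(C)C)c(F)c1 | intermediate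
12 | phenylsilyl enol ether of 13 | COCOc1ccc(C(O[SiH2]c2ccccc2)=C[C@@H]2[C@H]3[C@H](CC=C3C)C2(C)C)c(F)c1 | intermediate
13 | 1-[2-fluoro-4-(methoxymethoxy)phenyl]-2-[(1S,5R,6R)-4,7,7-trimethylbicyclo[3.2.0]hept-3-en-6-yl]ethan-1-one (endo) | COCOc1ccc(C(=O)C[C@@H]2[C@H]3[C@H](CC=C3C)C2(C)C)c(F)c1 | intermediate
14 | 4-bromoresorcinol | Oc1ccc(Br)c(O)c1 | starting material
15 | 2-bromo-5-[(tert-butyldimethylsilyl)oxy]phenol | CC(C)(C)[Si](C)(C)Oc1ccc(Br)c(O)c1 | intermediate
16 | 2-bromo-5-[(tert-butyldimethylsilyl)oxy]-4-iodophenol | CC(C)(C)[Si](C)(C)Oc1cc(O)c(Br)cc1I | intermediate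
17 | [4-bromo-2-iodo-5-(methoxymethoxy)phenoxy](tert-butyl)dimethylsilane | CC(C)(C)[Si](C)(C)Oc1cc(OCOC)c(Br)cc1I | intermediate
18 | 2-{5-bromo-2-[(tert-butyldimethylsilyl)oxy]-4-(methoxymethoxy)phenyl}-1-[2-fluoro-4-(methoxymethoxy)phenyl]-2-[(1S,5R,6S)-4,7,7-trimethylbicyclo[3.2.0]hept-3-en-6-yl]ethan-1-one (C11 epimers) | COCOc1ccc(C(=O)C(c2cc(Br)c(OCOC)cc2O[Si](C)(C)C(C)(C)C)[C@@H]2[C@H]3[C@H](CC=C3C)C2(C)C)c(F)c1 | intermediate
19 | caesium phenoxide derived from 18 | COCOc1ccc(C(=O)C(c2cc(Br)c(OCOC)cc2[O-])[C@@H]2[C@H]3[C@H](CC=C3C)C2(C)C)c(F)c1.[Cs+] | intermediate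
20 | 2-bromo-3,7-bis(methoxymethoxy)-11-[(1S,5R,6S)-4,7,7-trimethylbicyclo[3.2.0]hept-3-en-6-yl]dibenzo[b,f]oxepin-10(11H)-one (C11 epimers) | Brc1cc2c(cc1OCOC)Oc1cc(OCOC)ccc1C(=O)C2[C@@H]2[C@H]3[C@H](CC=C3C)C2(C)C | intermediate
21 | hexacyclic bromo enol ether, bis(MOM) ether (Ca R, Cb R, Cc S, Cd R) | Brc1cc2c(cc1OCOC)Oc1cc(OCOC)ccc1C1=C2[C@@H]2[C@H]3[C@H](CC[C@@]3(C)O1)C2(C)C | intermediate
22 | prenylboronic acid pinacol ester | CC(C)=CCB1OC(C)(C)C(C)(C)O1 | starting material
23 | bis(MOM) ether of the target | CC(C)=CCc1cc2c(cc1OCOC)Oc1cc(OCOC)ccc1C1=C2[C@@H]2[C@H]3[C@H](CC[C@@]3(C)O1)C2(C)C | intermediate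
24 | bis(trimethylsilyl) ether of the target | CC(C)=CCc1cc2c(cc1O[Si](C)(C)C)Oc1cc(O[Si](C)(C)C)ccc1C1=C2[C@@H]2[C@H]3[C@H](CC[C@@]3(C)O1)C2(C)C | intermediate
25 | CNP0185814.1 (Ca R, Cb R, Cc S, Cd R) | CC(C)=CCc1cc2c(cc1O)Oc1cc(O)ccc1C1=C2[C@@H]2[C@H]3[C@H](CC[C@@]3(C)O1)C2(C)C | target

Total step count: 14. Longest linear sequence: 10 steps (1, 2, 3, 5, 6, 10, 11, 12, 13, 14).

Steps most likely to fail

Step 12. The ketone oxygen may capture the electrophilic Cd too slowly. Proton loss (alkene isomerisation) or simple reduction of the radical to the saturated ring could then take over.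
- The fallback uses known chemistry at a lower oxidation level and sets out from 20.
- NaBH4 in MeOH–THF at 0 °C should reduce the C10 ketone to the 10,11-dihydrodibenzoxepin-10-ol F1 as a diastereomer mixture.
- The established Co(L)/N-fluoro-2,4,6-trimethylpyridinium triflate/PhSiH3 hydroalkoxylation, now with a free secondary alcohol as nucleophile, closes the same O–Cd bond from the same concave face and should give the 10,11-dihydro pyran F2.
- DDQ in dioxane then abstracts the C10 hydride, which is a para-alkoxybenzyl ether position. Loss of the C11 proton installs the C10=C11 double bond.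
- All diastereomers converge and the route is rejoined at 21.

Step 10. Crowding at the methylene next to the concave face may slow enolate binding and reductive elimination. Protodeiodination or oxidative addition at the bromide could then intervene.
- The fallback reverses the order of the two bonds that make the oxepine and sets out from 13 and 17.
- CsF in DMF at 100 °C joins them first by an intermolecular desilylative SNAr reaction to the diaryl ether ketone F3.
- Pd2(dba)3, Xantphos and K3PO4 then effect a ring-closing ketone α-arylation at the iodide. Here the tether, not concentration, brings C11 to palladium.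
- This closes the seven-membered ring, bypasses 18 and 19, and rejoins the route at 20.

Step 14. The silyl triflate may ionise the tertiary O–Cd bond, or acid formed during hydrolysis may cyclise the ortho-prenylphenol to a chroman.
- The fallback changes the order of events so that the prenyl group never meets a Lewis acid, and it sets out from 21.
- The MOM groups are removed at the bromide stage (TMSOTf, 2,2'-bipyridyl, then water) to give the bromo diphenol F4.
- The Suzuki–Miyaura prenylation with 22, PdCl2(IPent)(3-chloropyridine) and aqueous KOH is then run on the bis(phenoxide). After neutral work-up it should deliver 25 directly.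

Further compounds
F1 | step 12 | 2-bromo-3,7-bis(methoxymethoxy)-11-[(1S,5R,6S)-4,7,7-trimethylbicyclo[3.2.0]hept-3-en-6-yl]-10,11-dihydrodibenzo[b,f]oxepin-10-ol (C10/C11 diastereomers) | Brc1cc2c(cc1OCOC)Oc1cc(OCOC)ccc1C(O)C2[C@@H]2[C@H]3[C@H](CC=C3C)C2(C)C
F2 | step 12 | 10,11-dihydro derivative of 21 (C10/C11 diastereomers) | Brc1cc2c(cc1OCOC)Oc1cc(OCOC)ccc1C1C2[C@@H]2[C@H]3[C@H](CC[C@@]3(C)O1)C2(C)C
F3 | step 10 | 1-{2-[4-bromo-2-iodo-5-(methoxymethoxy)phenoxy]-4-(methoxymethoxy)phenyl}-2-[(1S,5R,6R)-4,7,7-trimethylbicyclo[3.2.0]hept-3-en-6-yl]ethan-1-one | COCOc1ccc(C(=O)C[C@@H]2[C@H]3[C@H](CC=C3C)C2(C)C)c(Oc2cc(OCOC)c(Br)cc2I)c1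
F4 | step 14 | bromo diphenol (21 without the MOM groups) | Brc1cc2c(cc1O)Oc1cc(O)ccc1C1=C2[C@@H]2[C@H]3[C@H](CC[C@@]3(C)O1)C2(C)C
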